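**Retrosynthetic overview** (ring A = the methylcyclohexene ring, ring B = the cyclohexane ring carrying nitrogen and the oxanyl group; naphthalene numbering: C1 bears N, C4 the oxanyl group, C4a/C8a are the ring-fusion carbons, C5=C6 is the alkene)
1. Target 21 comes from amine 20 by N-formylation, and 20 from cis-octalone 17 by tert-butanesulfinyl ketimine formation and methyl addition; the methyl group enters last, anti to the axial ring-fusion bond, which puts nitrogen cis to ring A.
2. Ring A of 17 is closed in one operation from monocyclic 2-(2-iodoethyl)enone 13 and propyne: C4a–C5 and C6–C7 are formed by a nickel-catalysed enone/alkyne/alkylzinc annulation (formal [4+2]).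
3. Enabling feature: the ring-A alkene CH=C(CH3) (C5=C6) is flanked by two ring σ-bonds. One goes to C4a, which is β to C1 of ring B (a latent ketone); the other goes to C7, which is joined through C8 to the α ring-fusion carbon C8a. Ring A is therefore propyne added cis across the β-carbon of a cyclohexenone and a carbanion tethered to its α-carbon.
4. Ring B (enone 11) comes from aldehyde 5 and vinyl ketone 9 by organocatalytic Michael addition/aldol condensation; 5 comes from (S)-linalool 1 by chloroetherification (oxane ring) and hydroboration–oxidation.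
5. Order of ring formation: oxane ring, then ring B, then ring A.

Key step: step 9

Assumption: (S)-(+)-linalool of high enantiomeric purity, 4-[(tert-butyldimethylsilyl)oxy]butanal and propyne (solution in THF) are taken as commercial.

Step 1
Reactants: 1 (S)-(+)-linalool
Product: 2 (2S,5R)-5-chloro-2-ethenyl-2,6,6-trimethyloxane
Conditions: N-chlorosuccinimide, Ph3P=S (10 mol%), CH2Cl2, −20 to 0 °C; chromatographic separation of the C5 epimers
Reagents that add atoms: N-chlorosuccinimide, O=C1CCC(=O)N1Cl
Why: Chloroetherification (halocyclisation): the chloronium ion on the trisubstituted alkene is opened 6-endo by the tertiary hydroxyl at the more substituted carbon through a chair transition state with equatorial C–Cl; C5 is expected to form with little facial control (vinyl and methyl on C2 are of similar size), so the (2S,5R) epimer is isolated by chromatography and the other discarded.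

Step 2
Reactants: 2 (2S,5R)-5-chloro-2-ethenyl-2,6,6-trimethyloxane
Product: 4 2-[(2S,5R)-5-chloro-2,6,6-trimethyloxan-2-yl]ethan-1-ol, via alkyl-9-borabicyclononane 3 (not isolated)
Conditions: 9-BBN, THF, 0 °C to rt; then H2O2, aq. NaOH, 0 °C
Reagents that add atoms: hydrogen peroxide, OO
Why: Hydroboration–oxidation: 9-BBN adds anti-Markovnikov to the only monosubstituted alkene and oxidation gives the primary alcohol; no stereocentre is formed or touched.

Step 3
Reactants: 4 2-[(2S,5R)-5-chloro-2,6,6-trimethyloxan-2-yl]ethan-1-ol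
Product: 5 2-[(2S,5R)-5-chloro-2,6,6-trimethyloxan-2-yl]acetaldehyde
Conditions: Dess–Martin periodinane, CH2Cl2, 0 °C to rt
Reagents that add atoms: none
Why: Dess–Martin oxidation under neutral conditions stops at the aldehyde and avoids β-elimination of the ring oxygen.

Step 4
Reactants: 6 4-[(tert-butyldimethylsilyl)oxy]butanal; 7 vinylmagnesium bromide
Product: 8 6-[(tert-butyldimethylsilyl)oxy]hex-1-en-3-ol (racemic)
Conditions: THF, −78 to 0 °C; then AcOH, H2O
Reagents that add atoms: none
Why: Grignard 1,2-addition to the aldehyde; the new carbinol centre is racemic and is removed in step 5.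

Step 5
Reactants: 8 6-[(tert-butyldimethylsilyl)oxy]hex-1-en-3-ol
Product: 9 6-[(tert-butyldimethylsilyl)oxy]hex-1-en-3-one
Conditions: Dess–Martin periodinane, CH2Cl2, 0 °C; used at once
Reagents that add atoms: none
Why: Dess–Martin oxidation of the allylic alcohol gives the vinyl ketone under neutral conditions that do not trigger its polymerisation.

Step 6
Reactants: 5 2-[(2S,5R)-5-chloro-2,6,6-trimethyloxan-2-yl]acetaldehyde; 9 6-[(tert-butyldimethylsilyl)oxy]hex-1-en-3-one
Product: 11 (4R)-2-{2-[(tert-butyldimethylsilyl)oxy]ethyl}-4-[(2S,5R)-5-chloro-2,6,6-trimethyloxan-2-yl]cyclohex-2-en-1-one, via Michael adduct keto-aldehyde 10 (not isolated)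
Conditions: (S)-2-[diphenyl(trimethylsilyloxy)methyl]pyrrolidine (20 mol%), 4-nitrophenol (20 mol%), CH2Cl2, 0 °C to rt; then Bn2NH·CF3CO2H (30 mol%), toluene, 50 °C
Reagents that add atoms: none
Why: Enamine-catalysed Michael addition followed by ammonium-salt-mediated intramolecular aldol condensation (organocatalytic Robinson-type annulation): the (S)-catalyst shields one face of the E-enamine so that C4 of 11 should form R (catalyst control, same sense as the known additions of aldehydes to nitroalkenes and vinyl ketones), and the ring closes through the only ketone α-carbon that gives a six-membered ring, under conditions too mild to epimerise C4.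

Step 7
Reactants: 11 (4R)-2-{2-[(tert-butyldimethylsilyl)oxy]ethyl}-4-[(2S,5R)-5-chloro-2,6,6-trimethyloxan-2-yl]cyclohex-2-en-1-one
Product: 12 (4R)-4-[(2S,5R)-5-chloro-2,6,6-trimethyloxan-2-yl]-2-(2-hydroxyethyl)cyclohex-2-en-1-one
Conditions: HF·pyridine, THF, 0 °C
Reagents that add atoms: none
Why: Fluoride cleavage of the primary silyl ether in a non-alcoholic medium leaves the enone, the chloride and the oxane untouched and avoids ketal formation.

Step 8
Reactants: 12 (4R)-4-[(2S,5R)-5-chloro-2,6,6-trimethyloxan-2-yl]-2-(2-hydroxyethyl)cyclohex-2-en-1-one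
Product: 13 (4R)-4-[(2S,5R)-5-chloro-2,6,6-trimethyloxan-2-yl]-2-(2-iodoethyl)cyclohex-2-en-1-one
Conditions: I2, PPh3, imidazole, CH2Cl2, 0 °C
Reagents that add atoms: iodine, II
Why: Appel-type iodination of the primary alcohol (SN2 at CH2) under near-neutral conditions; no stereocentre is involved.

Step 9
Reactants: 13 (4R)-4-[(2S,5R)-5-chloro-2,6,6-trimethyloxan-2-yl]-2-(2-iodoethyl)cyclohex-2-en-1-one; 14 propyne
Product: 17 (4R,4aS,8aS)-4-[(2S,5R)-5-chloro-2,6,6-trimethyloxan-2-yl]-6-methyl-3,4,4a,7,8,8a-hexahydronaphthalen-1(2H)-one, via alkylzinc iodide 15 (not isolated), via zinc enolate 16 (not isolated)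
Conditions: Zn dust, LiCl, THF, 30 °C; then Ni(cod)2 (10 mol%), propyne (slow addition), THF, 0 °C to rt; then AcOH, −78 °C
Reagents that add atoms: none
Why: Proposed new method: a ring-closing version of the nickel-catalysed alkylative coupling of an enone, an alkyne and an organozinc, whose intermolecular three-component form is the closest known reaction: zerovalent nickel joins the β-carbon of the enone (C3 of 13, C4a of 17) to the CH carbon of propyne by oxidative cyclisation, giving an O-bound nickel enolate with nickel on the methyl-bearing alkenyl carbon, the alkylzinc tethered to C2 then transmetalates (carbon to nickel, enolate to zinc), and C(sp2)–C(sp3) reductive elimination closes ring A and leaves zinc enolate 16. Ring A is thus closed by reductive elimination from a seven-membered nickelacycle (a formal [4+2] with propyne as the two-carbon partner), not by an exo or endo attack, and cis carbometalation places C4a and C7 on the same side of the new C5=C6 bond, as the ring requires. The regiochemistry (CH= next to C4a, C(CH3)= next to C7) follows the known preference for bond formation between the enone β-carbon and the less hindered alkyne carbon, and the tether delivers the alkyl group to nickel. C4a is set by approach of the nickel–alkyne unit anti to the pseudoequatorial oxanyl group on C4 (substrate control, as in conjugate additions to 4-substituted cyclohexenones); C8a is set afterwards by kinetic protonation of 16 on the face of the C4a hydrogen, which is free of 1,3-diaxial hydrogens, and this should give the cis-fused ketone as in the kinetic ketonisation of 1-decalone enolates. The step needs alkyl transfer to win over β-hydride elimination (phosphine-free nickel), zinc insertion only at the primary C–I bond (the hindered secondary chloride is inert) and a cold, non-basic quench so that the cis ring fusion does not equilibrate.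

Step 10
Reactants: 17 (4R,4aS,8aS)-4-[(2S,5R)-5-chloro-2,6,6-trimethyloxan-2-yl]-6-methyl-3,4,4a,7,8,8a-hexahydronaphthalen-1(2H)-one
Product: 18 (R)-N-{(4R,4aR,8aS)-4-[(2S,5R)-5-chloro-2,6,6-trimethyloxan-2-yl]-6-methyl-3,4,4a,7,8,8a-hexahydronaphthalen-1(2H)-ylidene}-2-methylpropane-2-sulfinamide
Conditions: (R)-tert-butanesulfinamide, Ti(OEt)4, THF, 45 °C
Reagents that add atoms: (R)-2-methylpropane-2-sulfinamide, CC(C)(C)[S@@](=O)N
Why: Titanium-mediated condensation of a ketone with tert-butanesulfinamide (Ti(OEt)4 as Lewis acid and water scavenger) gives the N-sulfinyl ketimine with the sulfinyl group anti to the branched ring-fusion carbon; the lowest workable temperature is used to protect the epimerisable cis ring fusion.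

Step 11
Reactants: 18 (R)-N-sulfinyl ketimine of 17
Product: 19 (R)-N-{(1R,4R,4aR,8aS)-4-[(2S,5R)-5-chloro-2,6,6-trimethyloxan-2-yl]-1,6-dimethyl-1,2,3,4,4a,7,8,8a-octahydronaphthalen-1-yl}-2-methylpropane-2-sulfinamide
Conditions: AlMe3, toluene, −78 °C; then MeLi, −78 °C; H2O
Reagents that add atoms: methyllithium, [Li]C
Why: 1,2-Addition of an organolithium to an AlMe3-activated N-sulfinyl ketimine: methyl is delivered axially, on the face anti to the axial C8a–C8 bond, a sense that the (R)-sulfinyl chelate model is expected to reinforce, so that nitrogen ends equatorial and cis to ring A (1R).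

Step 12
Reactants: 19 (R)-sulfinamide
Product: 20 (1R,4R,4aR,8aS)-4-[(2S,5R)-5-chloro-2,6,6-trimethyloxan-2-yl]-1,6-dimethyl-1,2,3,4,4a,7,8,8a-octahydronaphthalen-1-amine
Conditions: HCl (4 M in dioxane), MeOH, 0 °C; then aq. NaOH
Reagents that add atoms: none
Why: Acidic methanolysis of the N–S bond (standard removal of the sulfinyl group); the trisubstituted alkene, the chloride and the oxane should survive brief cold anhydrous HCl.

Step 13
Reactants: 20 tert-alkyl amine
Product: 21 N-{(1R,4R,4aR,8aS)-4-[(2S,5R)-5-chloro-2,6,6-trimethyloxan-2-yl]-1,6-dimethyl-1,2,3,4,4a,7,8,8a-octahydronaphthalen-1-yl}formamide (CNP0241933.4)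
Conditions: 2,2,2-trifluoroethyl formate, THF, 60 °C
Reagents that add atoms: 2,2,2-trifluoroethyl formate, O=COCC(F)(F)F
Why: N-Formylation of the hindered tert-alkyl amine by acyl transfer from an activated formate ester; no stereocentre is affected.

**Compound list**
1 | (S)-(+)-linalool | C=C[C@@](C)(O)CCC=C(C)C | starting material
2 | (2S,5R)-5-chloro-2-ethenyl-2,6,6-trimethyloxane | C=C[C@]1(C)CC[C@@H](Cl)C(C)(C)O1 | intermediate
3 | 9-{2-[(2R,5R)-5-chloro-2,6,6-trimethyloxan-2-yl]ethyl}-9-borabicyclo[3.3.1]nonane | C(C[C@]1(C)CC[C@@H](Cl)C(C)(C)O1)B1C2CCCC1CCC2 | intermediate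
4 | 2-[(2S,5R)-5-chloro-2,6,6-trimethyloxan-2-yl]ethan-1-ol | OCC[C@]1(C)CC[C@@H](Cl)C(C)(C)O1 | intermediate
5 | 2-[(2S,5R)-5-chloro-2,6,6-trimethyloxan-2-yl]acetaldehyde | O=CC[C@]1(C)CC[C@@H](Cl)C(C)(C)O1 | intermediate
6 | 4-[(tert-butyldimethylsilyl)oxy]butanal | O=CCCCO[Si](C)(C)C(C)(C)C | starting material
7 | vinylmagnesium bromide | C=C[Mg]Br | starting material
8 | 6-[(tert-butyldimethylsilyl)oxy]hex-1-en-3-ol (racemic) | C=CC(O)CCCO[Si](C)(C)C(C)(C)C | intermediate
9 | 6-[(tert-butyldimethylsilyl)oxy]hex-1-en-3-one | C=CC(=O)CCCO[Si](C)(C)C(C)(C)C | intermediate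
10 | (2S)-8-[(tert-butyldimethylsilyl)oxy]-2-[(2S,5R)-5-chloro-2,6,6-trimethyloxan-2-yl]-5-oxooctanal | O=C[C@H]([C@]1(C)CC[C@@H](Cl)C(C)(C)O1)CCC(=O)CCCO[Si](C)(C)C(C)(C)C | intermediate
11 | (4R)-2-{2-[(tert-butyldimethylsilyl)oxy]ethyl}-4-[(2S,5R)-5-chloro-2,6,6-trimethyloxan-2-yl]cyclohex-2-en-1-one | O=C1CC[C@@H]([C@]2(C)CC[C@@H](Cl)C(C)(C)O2)C=C1CCO[Si](C)(C)C(C)(C)C | intermediate
12 | (4R)-4-[(2S,5R)-5-chloro-2,6,6-trimethyloxan-2-yl]-2-(2-hydroxyethyl)cyclohex-2-en-1-one | O=C1CC[C@@H]([C@]2(C)CC[C@@H](Cl)C(C)(C)O2)C=C1CCO | intermediate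
13 | (4R)-4-[(2S,5R)-5-chloro-2,6,6-trimethyloxan-2-yl]-2-(2-iodoethyl)cyclohex-2-en-1-one | O=C1CC[C@@H]([C@]2(C)CC[C@@H](Cl)C(C)(C)O2)C=C1CCI | intermediate
14 | propyne | CC#C | starting material
15 | {2-[(3R)-3-[(2S,5R)-5-chloro-2,6,6-trimethyloxan-2-yl]-6-oxocyclohex-1-en-1-yl]ethyl}zinc iodide | O=C1CC[C@@H]([C@]2(C)CC[C@@H](Cl)C(C)(C)O2)C=C1CC[Zn]I | intermediate
16 | iodozinc enolate of ketone 17 (C1=C8a enolate, ring A closed) | CC1=C[C@H]2[C@H]([C@]3(C)CC[C@@H](Cl)C(C)(C)O3)CCC(O[Zn]I)=C2CC1 | intermediate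
17 | (4R,4aS,8aS)-4-[(2S,5R)-5-chloro-2,6,6-trimethyloxan-2-yl]-6-methyl-3,4,4a,7,8,8a-hexahydronaphthalen-1(2H)-one (cis-fused) | CC1=C[C@H]2[C@H]([C@]3(C)CC[C@@H](Cl)C(C)(C)O3)CCC(=O)[C@H]2CC1 | intermediate
18 | (R)-N-tert-butanesulfinyl ketimine of 17 (C=N geometry labile, sulfinyl anti to C8a expected) | CC1=C[C@H]2[C@H]([C@]3(C)CC[C@@H](Cl)C(C)(C)O3)CCC(=N[S@](=O)C(C)(C)C)[C@H]2CC1 | intermediate
19 | (R)-N-{(1R,4R,4aR,8aS)-4-[(2S,5R)-5-chloro-2,6,6-trimethyloxan-2-yl]-1,6-dimethyl-1,2,3,4,4a,7,8,8a-octahydronaphthalen-1-yl}-2-methylpropane-2-sulfinamide | CC1=C[C@H]2[C@H]([C@]3(C)CC[C@@H](Cl)C(C)(C)O3)CC[C@@](C)(N[S@](=O)C(C)(C)C)[C@H]2CC1 | intermediate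
20 | (1R,4R,4aR,8aS)-4-[(2S,5R)-5-chloro-2,6,6-trimethyloxan-2-yl]-1,6-dimethyl-1,2,3,4,4a,7,8,8a-octahydronaphthalen-1-amine | CC1=C[C@H]2[C@H]([C@]3(C)CC[C@@H](Cl)C(C)(C)O3)CC[C@@](C)(N)[C@H]2CC1 | intermediate
21 | N-{(1R,4R,4aR,8aS)-4-[(2S,5R)-5-chloro-2,6,6-trimethyloxan-2-yl]-1,6-dimethyl-1,2,3,4,4a,7,8,8a-octahydronaphthalen-1-yl}formamide | CC1=C[C@H]2[C@H]([C@]3(C)CC[C@@H](Cl)C(C)(C)O3)CC[C@@](C)(NC=O)[C@H]2CC1 | target

**Totals**
Total step count: 13. Longest linear sequence: 11 steps (1, 2, 3, 6, 7, 8, 9, 10, 11, 12, 13).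

**Steps most likely to fail**

Step 9. Alkyl transfer at nickel may lose to β-hydride elimination, to alkyne oligomerisation or to plain conjugate addition, and the cis ring fusion may equilibrate on quench. The fallback builds ring A by a Lewis-acid-promoted Diels–Alder reaction of known type. It sets out from aldehyde 5: annulation with methyl vinyl ketone under the conditions of step 6 gives (4R)-4-[(2S,5R)-5-chloro-2,6,6-trimethyloxan-2-yl]cyclohex-2-en-1-one F1. Trimethyl[(1E)-2-methylbuta-1,3-dien-1-yl]silane F2 is made from methyl vinyl ketone and (Me3Si)2CHLi by Peterson olefination. The EtAlCl2-promoted Diels–Alder reaction of F1 with F2 (CH2Cl2, −78 to −20 °C) should give the cis-fused allylsilane ketone F3; the diene methyl and the enone carbonyl orient "para", addition is anti to the oxanyl group, and suprafacial addition gives the cis fusion. Protodesilylation with allylic transposition (CF3CO2H, CH2Cl2, 0 °C) moves the double bond to C5=C6 and gives 17, where the route is rejoined.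

Step 1. Ene-type allylic chlorination or 5-exo closure may compete with the 6-endo chloroetherification, and C5 forms without facial control. The fallback sets C5 by reagent control and brings in chlorine by substitution. From 1, epoxidation of the trisubstituted alkene (Shi epoxidation: Oxone with the enantiomer of the fructose-derived ketone 1,2:4,5-di-O-isopropylidene-erythro-2,3-hexodiulo-2,6-pyranose that delivers the 6S epoxide) gives (3S,6S)-6,7-epoxy-3,7-dimethyloct-1-en-3-ol F4. Acid-catalysed 6-endo opening (camphorsulfonic acid, CH2Cl2) gives (3S,6S)-6-ethenyl-2,2,6-trimethyloxan-3-ol F5 after separation from the 5-exo (oxolane) isomer. Appel chlorination with inversion (PPh3, CCl4, 60 °C) gives 2.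

Step 10. The ring-fusion centre next to the carbonyl may epimerise through the enamine/aza-enolate under warm Lewis-acidic conditions, and the hindered ketone may condense incompletely. The fallback goes through a milder imine precursor. From 17, oximation (NH2OH·HCl, NaOAc, MeOH, rt) gives oxime F6; Ph2PCl/Et3N (−40 °C to rt) rearranges it to the N-diphenylphosphinoyl ketimine F7; MeMgBr (toluene/Et2O, −40 °C, same facial sense as in step 11) gives the phosphinic amide F8; HCl in MeOH cleaves the N–P bond and gives amine 20.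

**Further compounds**
F1 | step 9 | (4R)-4-[(2S,5R)-5-chloro-2,6,6-trimethyloxan-2-yl]cyclohex-2-en-1-one | O=C1CC[C@@H]([C@]2(C)CC[C@@H](Cl)C(C)(C)O2)C=C1
F2 | step 9 | trimethyl[(1E)-2-methylbuta-1,3-dien-1-yl]silane | C[Si](C)(C)/C=C(\C)C=C
F3 | step 9 | cis-fused 4-[(2S,5R)-5-chloro-2,6,6-trimethyloxan-2-yl]-6-methyl-5-(trimethylsilyl)-3,4,4a,5,8,8a-hexahydronaphthalen-1(2H)-one (C5 epimers) | CC1=CC[C@@H]2C(=O)CC[C@@H]([C@]3(C)CC[C@@H](Cl)C(C)(C)O3)[C@@H]2C1[Si](C)(C)C
F4 | step 1 | (3S,6S)-6,7-epoxy-3,7-dimethyloct-1-en-3-ol | C=C[C@@](C)(O)CC[C@@H]1OC1(C)C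
F5 | step 1 | (3S,6S)-6-ethenyl-2,2,6-trimethyloxan-3-ol | C=C[C@]1(C)CC[C@H](O)C(C)(C)O1
F6 | step 10 | oxime of ketone 17 | CC1=C[C@H]2[C@H]([C@]3(C)CC[C@@H](Cl)C(C)(C)O3)CCC(=NO)[C@H]2CC1
F7 | step 10 | N-(diphenylphosphinoyl) ketimine of 17 | CC1=C[C@H]2[C@H]([C@]3(C)CC[C@@H](Cl)C(C)(C)O3)CCC(=NP(=O)(c4ccccc4)c4ccccc4)[C@H]2CC1
F8 | step 10 | P,P-diphenylphosphinic amide of amine 20 | CC1=C[C@H]2[C@H]([C@]3(C)CC[C@@H](Cl)C(C)(C)O3)CC[C@@](C)(NP(=O)(c4ccccc4)c4ccccc4)[C@H]2CC1
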